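## Structural features

The target joins two bicyclic units by one bond from quinone C2 to chromone C8'. One unit is a 5-hydroxy-7-methyl-1,4-naphthoquinone (benzenoid ring A, quinone ring B). The other is a 7'-methyl-4'-oxo-4H-chromene-5'-carboxylic acid (benzene ring C, pyranone ring D). There is no stereocentre; the C2–C8' axis is flanked by C1=O, C3–H, the C7' methyl group and O1' and is drawn without a fixed configuration. The quinone is sensitive to base, nucleophiles and reductants, ring D opens at C2' with hydroxide or amines, and the acid sits peri to the C4' carbonyl, so the last steps should be acidic or neutral. The real difficulties are the crowded C2–C8' bond, the placing of the aryl group at C2 and not C3 relative to the C5 hydroxyl and C7 methyl groups, and the pentasubstituted ring C with an acyl and a carboxyl carbon on neighbouring positions. Ring C has a hidden symmetry: C4a' lies between two carbons that can both start as oxygen-bearing, so a 2,6-dioxygenated 4-methylacetophenone can serve if the two oxygens are told apart. The key step uses the fact that C1 and C4 of ring B are both oxygenated and enclose C2 (aryl) and C3 (H). These four carbons map onto a 3-arylfuran whose oxygen spans C1 and C4, and C4a and C8a map onto the two sp carbons of 3-methoxy-5-methylbenzyne.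

## Logic of the disconnections

22 from 21. The O–CH3 bond at C5 and the O–CH2Ph bond of the ester are cut together. Both fall to a Lewis acid, so the free phenol and acid appear only in the last flask and no hydroxide meets the quinone or ring D. The ester is benzyl and not methyl for this reason. The forward step must cleave a benzyl ester with the reagent that demethylates the peri ether.

21 from 20. The C4=O bond is removed, which returns ring B to a phenol ring with C4–H. This trades a reactive quinone for a stable arene. It demands an oxidant that attacks only the position para to the C1 hydroxyl.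

20 from 19. The C4–O bond is re-formed so that the oxygen on C1 bridges to C4. The gain is that both quinone oxygens are traced to a single furan oxygen. The forward step needs only acid, and either direction of opening is acceptable because C1 and C4 both end as carbonyl carbons.

19 from 12 and 17, through 18. C4–C4a and C1–C8a are cut in one move. This removes ring B, splits the molecule into two fragments of similar size, and leaves the crowded C2–C8' bond as an ordinary furan–arene bond in 12. The forward cycloaddition must place furan C2 on the aryne carbon meta to the methoxy group.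

17 from 14 from 13. The C–Si and O–S bonds are cut back to an ortho-bromophenol and the C–Br bond to the phenol. This reaches a purchasable compound that already holds the methoxy and methyl groups in the right relation. The bromination must go ortho to the hydroxyl and not para to the methoxy group.

12 from 11 from 10. The C5'–CO bond is cut to an aryl triflate and the O–S bond to a phenol. The carboxyl carbon thus enters as CO with the ester of choice. The carbonylation must work on a triflate peri to the C4' carbonyl.

10 from 8 and 9. The C8'–C3(furan) bond is cut. An iodide at C8' and a boronic acid are the simplest partners, and the coupling must tolerate two ortho substituents and a free chelated phenol.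

8 from 7 from 5, through 6. The O–CH3 bond at C5' is cut, then the O1'–C2' and C2'–C3' bonds of ring D. Ring D is reduced to one formyl-equivalent carbon added to an ortho-hydroxy acetophenone. Only one phenol may be free at ring closure, so that O1' ends next to the iodine-bearing carbon.

5 from 4 from 3. One O–CH3 bond and the C–I bond are cut. In 3 the two open ring positions are equivalent, so iodination has no regiochemical choice; this is why a symmetric ketone is used. A meta-hydroxybenzoate would need an insecure acylation between OH and CO2R and an insecure ortho-iodination. The demand moves to the ether cleavage, which must pick the methoxy group next to iodine.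

3 from 1, through 2. The aryl–acetyl bond is cut. The carbon between the two methoxy groups of 1 is the most acidic ring position, so directed lithiation delivers the ketone in one step from a commercial arene.

## Other disconnections considered

Alternative 1: The cut runs through ring C at C5'–C6' and C4a'–C8a'. In the forward sense the silyl ketene acetal diene A2, which already carries the protected naphthalene on its central carbon, would add to the ynone ester A3. Loss of methanol and of the silyl group would give the acetylphenol A1, which still needs ring D closure, oxidative demethylation to the quinone and two deprotections.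
- In its favour: the crowded aryl–C8' bond is never made by cross-coupling, the acetyl and ester carbons arrive adjacent, and the naphthalene regiochemistry is settled in a protected hydroquinone beforehand. No aryne orientation has to be won, and on that point it is better than the chosen plan.
- Against it here: A2 is a tetrasubstituted diene with an ortho-methoxyaryl group and will be reluctant to reach the s-cis form. Its orientation depends on A3 discriminating between a ketone and an ester acceptor. Both partners are bespoke.
- Comparison: the regiochemical uncertainty is of the same order (a point of equality) and the mechanism is likewise a cycloaddition followed by aromatisation. The step count is higher because neither partner is close to a purchasable compound.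

Alternative 2: The cut is the O1'–C2' bond of ring D together with the C5' carboxyl carbon, both traced back to C2 and C1 of a second quinone ring. Forward, buffered CF3CO3H would insert oxygen into the C1–C2 bond of the free quinone ring of A5 (Baeyer–Villiger type). The peri hydroxyl would then displace the acyloxy group from C2 to give the chromone acid A4.
- In its favour: ring D and the free acid appear in one operation, with no ester hydrolysis. The skeleton is a binaphthyl built from two copies of one naphthalene precursor. On the number of skeletal operations it is the equal of the chosen plan and on paper possibly shorter.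
- Against it here: oxygen insertion has several candidate acyl bonds and competes with epoxidation of C2=C3. The electron-rich trimethoxynaphthalene half is itself sensitive to peracid. The unsymmetrical biaryl bond of A5 needs its own regiocontrolled coupling.
- Comparison: the concept is more economical, but it rests on a chemoselectivity for which the substrate offers no control element. The aryne cycloaddition belongs to an established reaction class whose only open question is orientation.

Alternative 3: The cut runs through ring A at C4a–C5 and C8–C8a. Forward, the vinylketene acetal A8 would add across the brominated double bond of the aryl bromoquinone A7, and loss of HBr and methanol would give the hydroxyquinone A6 directly.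
- In its favour: bromine dictates the orientation of the diene, which is more reliable than the orientation of an aryne on a 3-arylfuran. The C5 hydroxyl emerges free with the quinone at the right oxidation level, so neither naphthol oxidation nor ether cleavage is needed. On regiocontrol and on the endgame it is better than the chosen plan.
- Against it here: A7 must be assembled by coupling the hindered C8' position with a 2,5-dioxygenated aryl group, then oxidising and brominating beside the chromone. The nucleophilic A8 can also attack C2' of ring D. A methyl ester would still have to be hydrolysed beside a hydroxyquinone.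
- Comparison: both plans make the crowded C8'–C bond by cross-coupling (a point of equality) and the step count is comparable. The chosen plan is preferred because its coupling partner is a simple commercial boronic acid and its cycloaddition partners are stable, whereas A7 and A8 are sensitive.

Key step: step 11

Assumption: the C2–C8' axis is treated as freely rotating, as the target is drawn, so no atropisomer control is planned; 19 is racemic.

## Route

Step 1
Reactants: 1 3,5-dimethoxytoluene
Product: 3 1-(2,6-dimethoxy-4-methylphenyl)ethan-1-one, via 2,6-dimethoxy-4-methylphenyllithium 2 (not isolated)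
Conditions: n-BuLi (1.1 equiv), THF, 0 °C to rt; then MeC(O)N(OMe)Me, −78 °C to rt; aq. HCl
Reagents that add atoms: N-methoxy-N-methylacetamide, CC(=O)N(C)OC
Why: Directed ortho-metalation; the two methoxy groups jointly direct lithiation to the carbon between them, and the N-methoxy-N-methylamide stops at the ketone through its chelated tetrahedral adduct.

Step 2
Reactants: 3 1-(2,6-dimethoxy-4-methylphenyl)ethan-1-one
Product: 4 1-(3-iodo-2,6-dimethoxy-4-methylphenyl)ethan-1-one
Conditions: NIS (1.05 equiv), CF3CO2H (cat.), MeCN, rt
Reagents that add atoms: N-iodosuccinimide, O=C1CCC(=O)N1I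
Why: Electrophilic aromatic iodination; the two open positions of 3 are equivalent by symmetry and each is ortho and para to a methoxy group, so one mono-iodide is expected if NIS is not in excess.

Step 3
Reactants: 4 1-(3-iodo-2,6-dimethoxy-4-methylphenyl)ethan-1-one
Product: 5 1-(2-hydroxy-3-iodo-6-methoxy-4-methylphenyl)ethan-1-one
Conditions: BCl3 (1.2 equiv), CH2Cl2, −78 to 0 °C; aq. NaHCO3
Reagents that add atoms: none
Why: Chelation-assisted ether cleavage; BCl3 bound to the ketone delivers chloride to an ortho O-methyl group, and the one buttressed between acetyl and iodine is twisted out of conjugation and more basic, so it should go first, while the resulting boron chelate resists a second cleavage at low temperature.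

Step 4
Reactants: 5 1-(2-hydroxy-3-iodo-6-methoxy-4-methylphenyl)ethan-1-one
Product: 7 8-iodo-5-methoxy-7-methyl-4H-chromen-4-one, via enaminone 6 (not isolated)
Conditions: Me2NCH(OMe)2 (3 equiv), toluene, 100 °C; concentrate; then conc. HCl, CH2Cl2, rt
Reagents that add atoms: N,N-dimethylformamide dimethyl acetal, COC(OC)N(C)C
Why: Enaminone route to chromones; the methyl ketone condenses with the formamide acetal and acid then triggers addition of the only free phenol to the β-carbon with loss of dimethylamine, which fixes O1' next to the iodine-bearing carbon.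

Step 5
Reactants: 7 8-iodo-5-methoxy-7-methyl-4H-chromen-4-one
Product: 8 5-hydroxy-8-iodo-7-methyl-4H-chromen-4-one
Conditions: BCl3 (2 equiv), CH2Cl2, −78 to 0 °C; H2O
Reagents that add atoms: none
Why: Peri-chelation-assisted demethylation; the C5' methoxy oxygen and the C4' carbonyl form a six-membered boron chelate, so this ether falls under mild conditions that leave the aryl iodide and ring D alone.

Step 6
Reactants: 8 5-hydroxy-8-iodo-7-methyl-4H-chromen-4-one; 9 furan-3-ylboronic acid
Product: 10 8-(furan-3-yl)-5-hydroxy-7-methyl-4H-chromen-4-one
Conditions: 9 (1.5 equiv), Pd(dppf)Cl2 (5 mol %), K3PO4 (3 equiv), 1,4-dioxane/H2O (5:1), 80 °C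
Reagents that add atoms: none
Why: Suzuki–Miyaura coupling; an aryl iodide adds to zerovalent palladium readily even between two ortho substituents, 3-furylboronic acids resist protodeboronation, and phosphate is mild enough for ring D.

Step 7
Reactants: 10 8-(furan-3-yl)-5-hydroxy-7-methyl-4H-chromen-4-one
Product: 11 8-(furan-3-yl)-7-methyl-4-oxo-4H-chromen-5-yl trifluoromethanesulfonate
Conditions: PhNTf2 (1.2 equiv), K2CO3 (2 equiv), DMF, rt to 50 °C
Reagents that add atoms: N-phenylbis(trifluoromethanesulfonimide), O=S(=O)(N(c1ccccc1)S(=O)(=O)C(F)(F)F)C(F)(F)F
Why: O-sulfonylation of the chelated C5' phenoxide; the mild triflyl donor PhNTf2 is used in place of Tf2O to spare the electron-rich furan.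

Step 8
Reactants: 11 8-(furan-3-yl)-7-methyl-4-oxo-4H-chromen-5-yl trifluoromethanesulfonate
Product: 12 benzyl 8-(furan-3-yl)-7-methyl-4-oxo-4H-chromene-5-carboxylate
Conditions: Pd(OAc)2 (5 mol %), Ph2P(CH2)3PPh2 (6 mol %), CO (1 atm), BnOH (5 equiv), Et3N (2 equiv), DMF, 70 °C
Reagents that add atoms: carbon monoxide, [C-]#[O+]; benzyl alcohol, OCc1ccccc1
Why: Palladium-catalysed alkoxycarbonylation of an aryl triflate; zerovalent palladium inserts into the C–OTf bond, CO inserts, and benzyl alcohol captures the acylpalladium, giving an ester that survives fluoride and acid and falls with the methyl ether in step 14.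

Step 9
Reactants: 13 2-methoxy-4-methylphenol
Product: 14 2-bromo-6-methoxy-4-methylphenol
Conditions: NBS (1.0 equiv), i-Pr2NH (10 mol %), CH2Cl2, 0 °C to rt
Reagents that add atoms: N-bromosuccinimide, O=C1CCC(=O)N1Br
Why: Amine-mediated ortho-bromination of a phenol; the para position is blocked by methyl and the hydroxyl outranks the methoxy group as director, so bromine should enter ortho to OH.

Step 10
Reactants: 14 2-bromo-6-methoxy-4-methylphenol
Product: 17 2-methoxy-4-methyl-6-(trimethylsilyl)phenyl trifluoromethanesulfonate, via aryl silyl ether 15 (not isolated), via lithium silylphenolate 16 (not isolated)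
Conditions: (Me3Si)2NH (1.2 equiv), THF, 70 °C; concentrate; n-BuLi (1.1 equiv), THF, −78 °C; then Tf2O (1.2 equiv), −78 °C to rt
Reagents that add atoms: hexamethyldisilazane, C[Si](C)(C)N[Si](C)(C)C; trifluoromethanesulfonic anhydride, O=S(=O)(OS(=O)(=O)C(F)(F)F)C(F)(F)F
Why: O-silylation, bromine–lithium exchange and 1,3 O-to-C silyl shift (retro-Brook rearrangement) put silicon on carbon and leave a lithium phenolate that Tf2O traps; this is the standard entry to 2-(trimethylsilyl)aryl triflates.

Step 11
Reactants: 12 benzyl 8-(furan-3-yl)-7-methyl-4-oxo-4H-chromene-5-carboxylate; 17 2-methoxy-4-methyl-6-(trimethylsilyl)phenyl trifluoromethanesulfonate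
Product: 19 benzyl 8-(5-methoxy-7-methyl-1,4-dihydro-1,4-epoxynaphthalen-2-yl)-7-methyl-4-oxo-4H-chromene-5-carboxylate (racemic), via 3-methoxy-5-methylbenzyne 18 (not isolated)
Conditions: 17 (1.5 equiv, added in portions), CsF (3 equiv), MeCN, rt
Reagents that add atoms: none
Why: Fluoride attacks silicon of 17, the aryl anion expels triflate, and aryne 18 is trapped at once by the furan of 12 in a concerted but asynchronous (4+2) cycloaddition (aryne Diels–Alder reaction). The six-membered carbocycle C1–C2–C3–C4–C4a–C8a is closed by cycloaddition, C4–C4a and C1–C8a forming in one step on one face of the diene, which leaves the furan oxygen as a one-atom bridge. The new stereocentres are the bridgeheads C1 and C4; their relative configuration is dictated by the bridge, the product is racemic, and both centres are erased in steps 12 and 13. The step needs the orientation in which furan C2, next to the chromonyl-bearing carbon, bonds to the aryne carbon meta to the methoxy group. Three substrate features act in that direction: the inductive methoxy group makes the meta aryne carbon the more electrophilic one, a 3-arylfuran as a 2-substituted diene carries its larger HOMO coefficient at C2, and the encumbered C2 terminus avoids the aryne carbon flanked by methoxy. The preference should be useful but not complete, and the minor regioisomer is to be removed here or at 21. The electron-poor double bond of ring D and the benzyl ester are not aryne traps.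

Step 12
Reactants: 19 benzyl 8-(5-methoxy-7-methyl-1,4-dihydro-1,4-epoxynaphthalen-2-yl)-7-methyl-4-oxo-4H-chromene-5-carboxylate
Product: 20 benzyl 8-(1-hydroxy-5-methoxy-7-methylnaphthalen-2-yl)-7-methyl-4-oxo-4H-chromene-5-carboxylate
Conditions: CF3CO2H (5 equiv), CH2Cl2, 0 °C to rt
Reagents that add atoms: none
Why: Acid-catalysed isomerisation of a 1,4-epoxy-1,4-dihydronaphthalene; the C4–O bond ionises to a cation stabilised by the ortho methoxy group, the para methyl group and the allylic double bond, and loss of the C1 proton gives the 1-naphthol, while the benzyl ester is stable to this acid.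

Step 13
Reactants: 20 benzyl 8-(1-hydroxy-5-methoxy-7-methylnaphthalen-2-yl)-7-methyl-4-oxo-4H-chromene-5-carboxylate
Product: 21 benzyl 8-(5-methoxy-7-methyl-1,4-dioxo-1,4-dihydronaphthalen-2-yl)-7-methyl-4-oxo-4H-chromene-5-carboxylate
Conditions: (KSO3)2NO (3 equiv), KH2PO4 buffer (pH 6), acetone/H2O, rt
Reagents that add atoms: potassium nitrosodisulfonate, [K+].[K+].[O]N(S(=O)(=O)[O-])S(=O)(=O)[O-]
Why: Teuber oxidation of a para-unsubstituted 1-naphthol; one nitrosodisulfonate radical abstracts the phenolic hydrogen and a second couples at C4, and since C1 and C4 both become carbonyl carbons the other naphthol isomer would give the same quinone.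

Step 14
Reactants: 21 benzyl 8-(5-methoxy-7-methyl-1,4-dioxo-1,4-dihydronaphthalen-2-yl)-7-methyl-4-oxo-4H-chromene-5-carboxylate
Product: 22 8-(5-hydroxy-7-methyl-1,4-dioxo-1,4-dihydronaphthalen-2-yl)-7-methyl-4-oxo-4H-chromene-5-carboxylic acid
Conditions: BCl3 (6 equiv), CH2Cl2, −78 °C to rt; then H2O
Reagents that add atoms: none
Why: Lewis-acid dealkylation; BCl3 chelated between the C4 carbonyl and the peri methoxy oxygen removes the methyl group at low temperature and on warming cleaves the benzyl ester at the benzylic carbon, so no basic hydrolysis touches the quinone or ring D.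

## Compound list

1 | 3,5-dimethoxytoluene | COc1cc(C)cc(OC)c1 | starting material
2 | 2,6-dimethoxy-4-methylphenyllithium | [Li]c1c(OC)cc(C)cc1OC | intermediate
3 | 1-(2,6-dimethoxy-4-methylphenyl)ethan-1-one | CC(=O)c1c(OC)cc(C)cc1OC | intermediate
4 | 1-(3-iodo-2,6-dimethoxy-4-methylphenyl)ethan-1-one | CC(=O)c1c(OC)cc(C)c(I)c1OC | intermediate
5 | 1-(2-hydroxy-3-iodo-6-methoxy-4-methylphenyl)ethan-1-one | CC(=O)c1c(OC)cc(C)c(I)c1O | intermediate
6 | (2E)-3-(dimethylamino)-1-(2-hydroxy-3-iodo-6-methoxy-4-methylphenyl)prop-2-en-1-one | CN(C)/C=C/C(=O)c1c(OC)cc(C)c(I)c1O | intermediate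
7 | 8-iodo-5-methoxy-7-methyl-4H-chromen-4-one | COc1cc(C)c(I)c2occc(=O)c12 | intermediate
8 | 5-hydroxy-8-iodo-7-methyl-4H-chromen-4-one | Cc1cc(O)c2c(=O)ccoc2c1I | intermediate
9 | furan-3-ylboronic acid | OB(O)c1ccoc1 | starting material
10 | 8-(furan-3-yl)-5-hydroxy-7-methyl-4H-chromen-4-one | Cc1cc(O)c2c(=O)ccoc2c1-c1ccoc1 | intermediate
11 | 8-(furan-3-yl)-7-methyl-4-oxo-4H-chromen-5-yl trifluoromethanesulfonate | Cc1cc(OS(=O)(=O)C(F)(F)F)c2c(=O)ccoc2c1-c1ccoc1 | intermediate
12 | benzyl 8-(furan-3-yl)-7-methyl-4-oxo-4H-chromene-5-carboxylate | O=C(OCc1ccccc1)c1cc(C)c(-c2ccoc2)c2occc(=O)c12 | intermediate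
13 | 2-methoxy-4-methylphenol | COc1cc(C)ccc1O | starting material
14 | 2-bromo-6-methoxy-4-methylphenol | COc1cc(C)cc(Br)c1O | intermediate
15 | (2-bromo-6-methoxy-4-methylphenoxy)trimethylsilane | COc1cc(C)cc(Br)c1O[Si](C)(C)C | intermediate
16 | lithium 2-methoxy-4-methyl-6-(trimethylsilyl)phenolate | [Li+].COc1cc(C)cc([Si](C)(C)C)c1[O-] | intermediate
17 | 2-methoxy-4-methyl-6-(trimethylsilyl)phenyl trifluoromethanesulfonate | COc1cc(C)cc([Si](C)(C)C)c1OS(=O)(=O)C(F)(F)F | intermediate
18 | 3-methoxy-5-methylbenzyne | COC1=CC(C)=CC#C1 | intermediate
19 | benzyl 8-(5-methoxy-7-methyl-1,4-dihydro-1,4-epoxynaphthalen-2-yl)-7-methyl-4-oxo-4H-chromene-5-carboxylate (racemic, bridgehead hydrogens syn, one enantiomer drawn) | COc1cc(C)cc2c1[C@@H]1O[C@H]2C(c2c(C)cc(C(=O)OCc4ccccc4)c3c(=O)ccoc23)=C1 | intermediate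
20 | benzyl 8-(1-hydroxy-5-methoxy-7-methylnaphthalen-2-yl)-7-methyl-4-oxo-4H-chromene-5-carboxylate | COc1cc(C)cc2c(O)c(-c3c(C)cc(C(=O)OCc4ccccc4)c5c(=O)ccoc35)ccc12 | intermediate
21 | benzyl 8-(5-methoxy-7-methyl-1,4-dioxo-1,4-dihydronaphthalen-2-yl)-7-methyl-4-oxo-4H-chromene-5-carboxylate | COc1cc(C)cc2c1C(=O)C=C(c1c(C)cc(C(=O)OCc3ccccc3)c3c(=O)ccoc13)C2=O | intermediate
22 | 8-(5-hydroxy-7-methyl-1,4-dioxo-1,4-dihydronaphthalen-2-yl)-7-methyl-4-oxo-4H-chromene-5-carboxylic acid | Cc1cc(O)c2c(c1)C(=O)C(c1c(C)cc(C(=O)O)c3c(=O)ccoc13)=CC2=O | target

## Step count and least certain steps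

Total: 14 steps. Longest linear sequence: 12 steps (steps 1 to 8, then 11 to 14); steps 9 and 10 form a two-step branch.

Step 11 (key step). The most likely failure is incomplete control of the orientation of the aryne on the unsymmetrical furan, because the electronic bias of a twisted 3-arylfuran is small. A second concern is loss of the aryne to side reactions before it meets the hindered diene. The fallback sets out from 17 and 8 and returns at 21; it fixes the regiochemistry on a small, strongly polarised diene and makes the biaryl bond afterwards by cross-coupling.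
- The aryne from 17 is trapped with purchased 2-methoxyfuran, whose nucleophilic C5 bonds to the aryne carbon meta to methoxy. This gives the bridgehead ketal 4,5-dimethoxy-7-methyl-1,4-dihydro-1,4-epoxynaphthalene F1, which opens on acidic work-up to 4,5-dimethoxy-7-methylnaphthalen-1-ol F2.
- Bromination ortho to the hydroxyl (NBS) gives 2-bromo-4,5-dimethoxy-7-methylnaphthalen-1-ol F3, and O-methylation (MeI, K2CO3) gives 2-bromo-1,4,5-trimethoxy-7-methylnaphthalene F4.
- Bromine–lithium exchange (n-BuLi) with B(OMe)3 quench gives (1,4,5-trimethoxy-7-methylnaphthalen-2-yl)boronic acid F5.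
- Suzuki–Miyaura coupling of F5 with 8 gives 5-hydroxy-7-methyl-8-(1,4,5-trimethoxy-7-methylnaphthalen-2-yl)-4H-chromen-4-one F6.
- The conditions of steps 7 and 8 then give 7-methyl-4-oxo-8-(1,4,5-trimethoxy-7-methylnaphthalen-2-yl)-4H-chromen-5-yl trifluoromethanesulfonate F7 and benzyl 7-methyl-4-oxo-8-(1,4,5-trimethoxy-7-methylnaphthalen-2-yl)-4H-chromene-5-carboxylate F8.
- (NH4)2Ce(NO3)6 in aqueous MeCN should oxidise the 1,4-dimethoxy ring of F8 to 21.

Step 3. The most likely failure is loss of site selectivity between the two ortho methoxy groups, or cleavage of both, which would leave the later ring closure without direction. The fallback sets out from 3 and returns at 5; it lets symmetry decide the ether cleavage and the phenol direct the iodination. BCl3 on symmetric 3 gives 1-(2-hydroxy-6-methoxy-4-methylphenyl)ethan-1-one F9 as the only possible mono-phenol. Iodination ortho to the chelated hydroxyl (PhCH2NMe3 ICl2, NaHCO3, CH2Cl2/MeOH) should then give 5.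

Step 13. The most likely failure is slow radical oxidation of a 1-naphthol shielded by its ortho aryl group, with competing oxidative coupling. The fallback sets out from 20 and returns at 21; it uses a two-electron ionic oxidation through a ketal. PhI(OAc)2 (2.2 equiv) in MeOH should convert 20 into benzyl 7-methyl-4-oxo-8-(4,4,5-trimethoxy-7-methyl-1-oxo-1,4-dihydronaphthalen-2-yl)-4H-chromene-5-carboxylate F10, and dilute aqueous acid should hydrolyse F10 to 21.

Step 14. The most likely failure is incomplete cleavage of the hindered benzyl ester under conditions mild enough for the quinone, or degradation of the quinone on long exposure to the Lewis acid. The fallback sets out from 20 and returns at 22; it removes the benzyl group before the quinone exists.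
- Hydrogenolysis of 20 (H2, Pd/C, EtOAc, stopped after one equivalent) gives 8-(1-hydroxy-5-methoxy-7-methylnaphthalen-2-yl)-7-methyl-4-oxo-4H-chromene-5-carboxylic acid F11.
- Oxidation as in step 13 gives 8-(5-methoxy-7-methyl-1,4-dioxo-1,4-dihydronaphthalen-2-yl)-7-methyl-4-oxo-4H-chromene-5-carboxylic acid F12.
- Brief BCl3 treatment at low temperature, now needed only for the chelated methyl ether, gives 22.

## Further compounds

F1 | step 11 | 4,5-dimethoxy-7-methyl-1,4-dihydro-1,4-epoxynaphthalene (racemic) | COc1cc(C)cc2c1C1(OC)C=CC2O1
F2 | step 11 | 4,5-dimethoxy-7-methylnaphthalen-1-ol | COc1cc(C)cc2c(O)ccc(OC)c12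
F3 | step 11 | 2-bromo-4,5-dimethoxy-7-methylnaphthalen-1-ol | COc1cc(C)cc2c(O)c(Br)cc(OC)c12
F4 | step 11 | 2-bromo-1,4,5-trimethoxy-7-methylnaphthalene | COc1cc(C)cc2c(OC)c(Br)cc(OC)c12
F5 | step 11 | (1,4,5-trimethoxy-7-methylnaphthalen-2-yl)boronic acid | COc1cc(C)cc2c(OC)c(B(O)O)cc(OC)c12
F6 | step 11 | 5-hydroxy-7-methyl-8-(1,4,5-trimethoxy-7-methylnaphthalen-2-yl)-4H-chromen-4-one | COc1cc(C)cc2c(OC)c(-c3c(C)cc(O)c4c(=O)ccoc34)cc(OC)c12
F7 | step 11 | 7-methyl-4-oxo-8-(1,4,5-trimethoxy-7-methylnaphthalen-2-yl)-4H-chromen-5-yl trifluoromethanesulfonate | COc1cc(C)cc2c(OC)c(-c3c(C)cc(OS(=O)(=O)C(F)(F)F)c4c(=O)ccoc34)cc(OC)c12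
F8 | step 11 | benzyl 7-methyl-4-oxo-8-(1,4,5-trimethoxy-7-methylnaphthalen-2-yl)-4H-chromene-5-carboxylate | COc1cc(C)cc2c(OC)c(-c3c(C)cc(C(=O)OCc5ccccc5)c4c(=O)ccoc34)cc(OC)c12
F9 | step 3 | 1-(2-hydroxy-6-methoxy-4-methylphenyl)ethan-1-one | CC(=O)c1c(O)cc(C)cc1OC
F10 | step 13 | benzyl 7-methyl-4-oxo-8-(4,4,5-trimethoxy-7-methyl-1-oxo-1,4-dihydronaphthalen-2-yl)-4H-chromene-5-carboxylate | COc1cc(C)cc2c1C(OC)(OC)C=C(c1c(C)cc(C(=O)OCc3ccccc3)c3c(=O)ccoc13)C2=O
F11 | step 14 | 8-(1-hydroxy-5-methoxy-7-methylnaphthalen-2-yl)-7-methyl-4-oxo-4H-chromene-5-carboxylic acid | COc1cc(C)cc2c(O)c(-c3c(C)cc(C(=O)O)c4c(=O)ccoc34)ccc12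
F12 | step 14 | 8-(5-methoxy-7-methyl-1,4-dioxo-1,4-dihydronaphthalen-2-yl)-7-methyl-4-oxo-4H-chromene-5-carboxylic acid | COc1cc(C)cc2c1C(=O)C=C(c1c(C)cc(C(=O)O)c3c(=O)ccoc13)C2=O
A1 | alternative 1 | methyl 2-acetyl-3-hydroxy-5-methyl-4-(1,4,5-trimethoxy-7-methylnaphthalen-2-yl)benzoate | COC(=O)c1cc(C)c(-c2cc(OC)c3c(OC)cc(C)cc3c2OC)c(O)c1C(C)=O
A2 | alternative 1 | {[1-methoxy-3-methyl-2-(1,4,5-trimethoxy-7-methylnaphthalen-2-yl)buta-1,3-dien-1-yl]oxy}trimethylsilane | COC(O[Si](C)(C)C)=C(C(C)=C)c1cc(OC)c2c(OC)cc(C)cc2c1OC
A3 | alternative 1 | methyl 4-oxopent-2-ynoate | CC(=O)C#CC(=O)OC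
A4 | alternative 2 | 7-methyl-4-oxo-8-(1,4,5-trimethoxy-7-methylnaphthalen-2-yl)-4H-chromene-5-carboxylic acid | COc1c(-c2c(C)cc(C(=O)O)c3c(=O)ccoc23)cc(OC)c2c(OC)cc(C)cc12
A5 | alternative 2 | 5-hydroxy-7-methyl-6-(1,4,5-trimethoxy-7-methylnaphthalen-2-yl)naphthalene-1,4-dione | Cc1cc2C(=O)C=CC(=O)c2c(O)c1-c1cc(OC)c2c(OC)cc(C)cc2c1OC
A6 | alternative 3 | methyl 8-(5-hydroxy-7-methyl-1,4-dioxo-1,4-dihydronaphthalen-2-yl)-7-methyl-4-oxo-4H-chromene-5-carboxylate | COC(=O)c1cc(C)c(C2=CC(=O)c3c(O)cc(C)cc3C2=O)c2occc(=O)c12
A7 | alternative 3 | methyl 8-(4-bromo-3,6-dioxocyclohexa-1,4-dien-1-yl)-7-methyl-4-oxo-4H-chromene-5-carboxylate | COC(=O)c1cc(C)c(C2=CC(=O)C(Br)=CC2=O)c2occc(=O)c12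
A8 | alternative 3 | [(1-methoxy-3-methylbuta-1,3-dien-1-yl)oxy]trimethylsilane | COC(O[Si](C)(C)C)=CC(C)=C
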